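The cis-fused decalin is disconnected through C5–C10 and C6–C7 (drimane numbering): ring B is a cyclohexene whose tetrasubstituted C8=C9 alkene marks it as a Diels–Alder adduct. An iminium-catalysed intramolecular Diels–Alder reaction of an acyclic trienal therefore closes rings A and B in one operation, sets C5 and C10, and leaves C8=C9 in place. In the precursor the C1–C4 tether hangs from the inside position of the fully substituted diene terminus C10 (8Z geometry), which allows only the cis ring fusion; the arylmethyl group is already on C9. A temporary formyl group on C6 activates the dienophile and is removed by decarbonylation; sulfation comes last.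

Key step: step 11

Assumption: the target is drawn as the free aryl hydrogen sulfate; it would be handled as a salt and is written throughout in the neutral acid form.

Shorthand: Ar = 2-(benzyloxy)-3-[(triisopropylsilyl)oxy]-5-{[(triisopropylsilyl)oxy]methyl}phenyl; TIPS = triisopropylsilyl. Carbocycle atoms carry drimane numbers (C1–C10; C11 is the benzylic CH2).

**Step 1**
Reactants: 1 3-bromo-4,5-dihydroxybenzaldehyde
Product: 2 4-(benzyloxy)-3-bromo-5-hydroxybenzaldehyde
Conditions: BnBr (1.05 equiv), NaHCO3, DMF, 40 °C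
Reagents that add atoms: benzyl bromide, BrCc1ccccc1
Why: The phenol para to the formyl group and ortho to bromine is the more acidic one, so a weak base should form only its phenoxide and the Williamson etherification should give the 4-O-benzyl ether regioselectively.

**Step 2**
Reactants: 2 4-(benzyloxy)-3-bromo-5-hydroxybenzaldehyde
Product: 3 2-(benzyloxy)-3-bromo-5-(hydroxymethyl)phenol
Conditions: NaBH4, MeOH/THF, 0 °C
Reagents that add atoms: none
Why: Borohydride reduction of the aryl aldehyde to the benzylic alcohol should leave the aryl bromide and the benzyl ether untouched.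

**Step 3**
Reactants: 3 2-(benzyloxy)-3-bromo-5-(hydroxymethyl)phenol
Product: 4 2-(benzyloxy)-1-bromo-3-[(triisopropylsilyl)oxy]-5-{[(triisopropylsilyl)oxy]methyl}benzene
Conditions: TIPSCl (2.4 equiv), imidazole, DMF, rt to 40 °C
Reagents that add atoms: triisopropylsilyl chloride, CC(C)[Si](Cl)(C(C)C)C(C)C
Why: Imidazole-promoted silylation should protect the phenol and the primary alcohol together as base-stable, fluoride-labile TIPS ethers.

**Step 4**
Reactants: 4 2-(benzyloxy)-1-bromo-3-[(triisopropylsilyl)oxy]-5-{[(triisopropylsilyl)oxy]methyl}benzene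
Product: 6 2-(benzyloxy)-3-[(triisopropylsilyl)oxy]-5-{[(triisopropylsilyl)oxy]methyl}benzaldehyde (Ar–CHO), via aryllithium 5 (not isolated)
Conditions: n-BuLi, THF, −78 °C; then DMF, −78 to 0 °C; aqueous work-up
Reagents that add atoms: N,N-dimethylformamide, CN(C)C=O
Why: Bromine–lithium exchange at −78 °C is faster than any attack on the ethers, and Bouveault formylation of the aryllithium should give the aldehyde that becomes C11.

**Step 5**
Reactants: 6 Ar–CHO; 7 pentane-2,4-dione
Product: 8 3-(Ar-methylidene)pentane-2,4-dione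
Conditions: piperidine (10 mol%), AcOH (10 mol%), 4 Å molecular sieves, toluene, 60 °C
Reagents that add atoms: none
Why: Knoevenagel condensation with the symmetric dione should give the arylidene dione without any alkene-geometry issue.

**Step 6**
Reactants: 8 3-(Ar-methylidene)pentane-2,4-dione
Product: 10 (2Z)-3-(Ar-methyl)-4-oxopent-2-en-2-yl trifluoromethanesulfonate, via lithium enolate 9 (not isolated)
Conditions: LiBH(sec-Bu)3, THF, −78 °C; then N-(5-chloropyridin-2-yl)bis(trifluoromethanesulfonyl)imide, −78 °C to rt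
Reagents that add atoms: N-(5-chloropyridin-2-yl)-1,1,1-trifluoro-N-(trifluoromethylsulfonyl)methanesulfonamide, FC(F)(F)S(=O)(=O)N(c1ccc(Cl)cn1)S(=O)(=O)C(F)(F)F
Why: Conjugate hydride addition to the doubly activated alkene should give the chelated U-shaped lithium β-diketonate, and its O-sulfonylation (reductive enolate triflation) should fix the triflate cis to the remaining acetyl group.

**Step 7**
Reactants: 11 2,2-dimethylpent-4-enal
Product: 12 (2E)-N-methoxy-N,4,4-trimethylhepta-2,6-dienamide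
Conditions: (EtO)2P(O)CH2C(O)N(OMe)Me, NaH, THF, 0 °C to rt
Reagents that add atoms: diethyl [2-(methoxy(methyl)amino)-2-oxoethyl]phosphonate, CCOP(=O)(CC(=O)N(C)OC)OCC
Why: Horner–Wadsworth–Emmons olefination of the non-enolisable aldehyde with the stabilised phosphonate anion should give the (E)-enamide, a masked enal that tolerates the next three steps.

**Step 8**
Reactants: 12 (2E)-N-methoxy-N,4,4-trimethylhepta-2,6-dienamide; 10 (2Z)-3-(Ar-methyl)-4-oxopent-2-en-2-yl trifluoromethanesulfonate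
Product: 14 (2E,8Z)-9-acetyl-10-Ar-N-methoxy-N,4,4,8-tetramethyldeca-2,8-dienamide, via alkylborane 13 (not isolated)
Conditions: 9-BBN-H, THF, rt; then 10, PdCl2(dppf) (5 mol%), aq. K3PO4, THF/DMF, 50 °C
Reagents that add atoms: none
Why: 9-BBN should hydroborate only the terminal monosubstituted alkene, and the B-alkyl Suzuki–Miyaura coupling of the vinylogous acyl triflate proceeds with retention, placing the chain cis to the acetyl group.

**Step 9**
Reactants: 14 (2E,8Z)-9-acetyl-10-Ar-N-methoxy-N,4,4,8-tetramethyldeca-2,8-dienamide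
Product: 15 (2E,8Z)-9-(Ar-methyl)-N-methoxy-N,4,4,8,10-pentamethylundeca-2,8,10-trienamide
Conditions: Ph3PCH3Br, KOtBu, THF, 0 °C to rt
Reagents that add atoms: methyltriphenylphosphonium bromide, C[P+](c1ccccc1)(c1ccccc1)c1ccccc1.[Br-]
Why: Wittig methylenation of the methyl ketone, with the N-methoxy-N-methyl amide inert to the ylide, should turn the acetyl group into the isopropenyl unit C8=C7 and complete the (Z)-diene.

**Step 10**
Reactants: 15 (2E,8Z)-9-(Ar-methyl)-N-methoxy-N,4,4,8,10-pentamethylundeca-2,8,10-trienamide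
Product: 16 (2E,8Z)-9-(Ar-methyl)-4,4,8,10-tetramethylundeca-2,8,10-trienal
Conditions: i-Bu2AlH, THF, −78 °C; aq. potassium sodium tartrate
Reagents that add atoms: none
Why: Hydride addition to the N-methoxy-N-methyl amide gives a chelated tetrahedral aluminium adduct that releases the enal only on work-up, so over-reduction should not occur.

**Step 11**
Reactants: 16 (2E,8Z)-9-(Ar-methyl)-4,4,8,10-tetramethylundeca-2,8,10-trienal
Product: 18 (4R,4aR,8aS)-1-(Ar-methyl)-2,5,5,8a-tetramethyl-3,4,4a,5,6,7,8,8a-octahydronaphthalene-4-carbaldehyde (cis-fused; drimane numbering 5R,6R,10S), via iminium ion 17 (not isolated)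
Conditions: (2R,5R)-5-benzyl-2-tert-butyl-3-methylimidazolidin-4-one·CF3CO2H (20 mol%), MeCN/H2O 98:2, 0 °C to rt
Reagents that add atoms: none
Why: Condensation of enal 16 with the imidazolidinone gives the (E)-iminium ion 17, whose lowered LUMO lets the tethered diene add in a concerted, asynchronous [4+2] cycloaddition before hydrolysis releases 18 and the catalyst; the closest known reaction type is the imidazolidinone-catalysed intramolecular Diels–Alder reaction of trienals. Ring A closes as a six-membered carbocycle through the C5–C10 bond (the tether-spanning bond of a type 1 intramolecular cycloaddition), and ring B closes as the cyclohexene of the [4+2] event through C5–C10 and C6–C7, with C8=C9 emerging from the diene. The relative configuration of C5 and C10 follows from the (8Z) diene: with the tether on the inside position of C10 only the transition state with C4 exo and the iminium endo can be reached, which places the C10 methyl and the C5 hydrogen cis. The absolute configuration follows from the catalyst, whose benzyl group shields one face of the iminium so that C10 should bond to the Re face of C5, giving 5R and hence 10S; C6 is also set (R) but is erased in step 12. The step needs the intramolecular cycloaddition to outrun acid-induced decomposition of the electron-rich diene and intermolecular reactions, which the absence of γ-hydrogens in 16 (no dienamine path), the buffered trifluoroacetate salt and moderate dilution should secure.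

**Step 12**
Reactants: 18 (4R,4aR,8aS)-1-(Ar-methyl)-2,5,5,8a-tetramethyl-3,4,4a,5,6,7,8,8a-octahydronaphthalene-4-carbaldehyde
Product: 19 (4aR,8aS)-1-(Ar-methyl)-2,5,5,8a-tetramethyl-3,4,4a,5,6,7,8,8a-octahydronaphthalene
Conditions: RhCl(PPh3)3 (1.1 equiv), toluene, 110 °C
Reagents that add atoms: none
Why: Tsuji–Wilkinson decarbonylation (acyl C–H insertion, CO extrusion, C–H reductive elimination) should remove the temporary C6 formyl group as rhodium-bound CO and leave C6 as CH2 without touching C5 or C10.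

**Step 13**
Reactants: 19 (4aR,8aS)-1-(Ar-methyl)-2,5,5,8a-tetramethyl-3,4,4a,5,6,7,8,8a-octahydronaphthalene
Product: 20 2-[(triisopropylsilyl)oxy]-4-{[(triisopropylsilyl)oxy]methyl}-6-{[(4aR,8aS)-2,5,5,8a-tetramethyl-3,4,4a,5,6,7,8,8a-octahydronaphthalen-1-yl]methyl}phenol
Conditions: H2 (1 atm), palladium on carbon (10 wt%), EtOAc, rt
Reagents that add atoms: none
Why: Hydrogenolysis of the benzyl aryl ether under neutral conditions should free only the phenol to be sulfated, because the tetrasubstituted alkene is too hindered to be hydrogenated and the silyl ethers are inert.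

**Step 14**
Reactants: 20 the phenol from step 13
Product: 21 2-[(triisopropylsilyl)oxy]-4-{[(triisopropylsilyl)oxy]methyl}-6-{[(4aR,8aS)-2,5,5,8a-tetramethyl-3,4,4a,5,6,7,8,8a-octahydronaphthalen-1-yl]methyl}phenyl hydrogen sulfate
Conditions: SO3·pyridine (3 equiv), pyridine, rt to 40 °C
Reagents that add atoms: sulfur trioxide–pyridine complex, [O-]S(=O)(=O)[n+]1ccccc1
Why: O-Sulfation of the single free phenol under basic conditions should place the sulfate unambiguously and avoid acid-induced addition of the phenol to C8=C9.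

**Step 15**
Reactants: 21 the silyl-protected aryl hydrogen sulfate
Product: 22 2-hydroxy-4-(hydroxymethyl)-6-{[(4aR,8aS)-2,5,5,8a-tetramethyl-3,4,4a,5,6,7,8,8a-octahydronaphthalen-1-yl]methyl}phenyl hydrogen sulfate (CNP0263972.2)
Conditions: Bu4NF (3 equiv), THF, 0 °C to rt; cation exchange at 0 °C
Reagents that add atoms: none
Why: Fluoride-mediated desilylation should cleave both TIPS ethers under non-acidic conditions that leave the aryl sulfate monoester and the alkene intact.

**Compound list**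

1 | 3-bromo-4,5-dihydroxybenzaldehyde | O=Cc1cc(O)c(O)c(Br)c1 | starting material
2 | 4-(benzyloxy)-3-bromo-5-hydroxybenzaldehyde | O=Cc1cc(O)c(OCc2ccccc2)c(Br)c1 | intermediate
3 | 2-(benzyloxy)-3-bromo-5-(hydroxymethyl)phenol | OCc1cc(O)c(OCc2ccccc2)c(Br)c1 | intermediate
4 | 2-(benzyloxy)-1-bromo-3-[(triisopropylsilyl)oxy]-5-{[(triisopropylsilyl)oxy]methyl}benzene | Brc1cc(CO[Si](C(C)C)(C(C)C)C(C)C)cc(O[Si](C(C)C)(C(C)C)C(C)C)c1OCc1ccccc1 | intermediate
5 | aryllithium Ar–Li (not isolated) | [Li]c1cc(CO[Si](C(C)C)(C(C)C)C(C)C)cc(O[Si](C(C)C)(C(C)C)C(C)C)c1OCc1ccccc1 | intermediate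
6 | 2-(benzyloxy)-3-[(triisopropylsilyl)oxy]-5-{[(triisopropylsilyl)oxy]methyl}benzaldehyde | O=Cc1cc(CO[Si](C(C)C)(C(C)C)C(C)C)cc(O[Si](C(C)C)(C(C)C)C(C)C)c1OCc1ccccc1 | intermediate
7 | pentane-2,4-dione | CC(=O)CC(C)=O | starting material
8 | 3-(Ar-methylidene)pentane-2,4-dione | CC(=O)C(=Cc1cc(CO[Si](C(C)C)(C(C)C)C(C)C)cc(O[Si](C(C)C)(C(C)C)C(C)C)c1OCc1ccccc1)C(C)=O | intermediate
9 | lithium (Z)-enolate of 3-(Ar-methyl)pentane-2,4-dione (not isolated) | CC(=O)/C(Cc1cc(CO[Si](C(C)C)(C(C)C)C(C)C)cc(O[Si](C(C)C)(C(C)C)C(C)C)c1OCc1ccccc1)=C(/C)O[Li] | intermediate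
10 | (2Z)-3-(Ar-methyl)-4-oxopent-2-en-2-yl trifluoromethanesulfonate | CC(=O)/C(Cc1cc(CO[Si](C(C)C)(C(C)C)C(C)C)cc(O[Si](C(C)C)(C(C)C)C(C)C)c1OCc1ccccc1)=C(/C)OS(=O)(=O)C(F)(F)F | intermediate
11 | 2,2-dimethylpent-4-enal | C=CCC(C)(C)C=O | starting material
12 | (2E)-N-methoxy-N,4,4-trimethylhepta-2,6-dienamide | C=CCC(C)(C)/C=C/C(=O)N(C)OC | intermediate
13 | (2E)-7-(9-borabicyclo[3.3.1]nonan-9-yl)-N-methoxy-N,4,4-trimethylhept-2-enamide (not isolated) | CON(C)C(=O)/C=C/C(C)(C)CCCB1C2CCCC1CCC2 | intermediate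
14 | (2E,8Z)-9-acetyl-10-Ar-N-methoxy-N,4,4,8-tetramethyldeca-2,8-dienamide | CON(C)C(=O)/C=C/C(C)(C)CCC/C(C)=C(/Cc1cc(CO[Si](C(C)C)(C(C)C)C(C)C)cc(O[Si](C(C)C)(C(C)C)C(C)C)c1OCc1ccccc1)C(C)=O | intermediate
15 | (2E,8Z)-9-(Ar-methyl)-N-methoxy-N,4,4,8,10-pentamethylundeca-2,8,10-trienamide | CON(C)C(=O)/C=C/C(C)(C)CCC/C(C)=C(/Cc1cc(CO[Si](C(C)C)(C(C)C)C(C)C)cc(O[Si](C(C)C)(C(C)C)C(C)C)c1OCc1ccccc1)C(C)=C | intermediate
16 | (2E,8Z)-9-(Ar-methyl)-4,4,8,10-tetramethylundeca-2,8,10-trienal | O=C/C=C/C(C)(C)CCC/C(C)=C(/Cc1cc(CO[Si](C(C)C)(C(C)C)C(C)C)cc(O[Si](C(C)C)(C(C)C)C(C)C)c1OCc1ccccc1)C(C)=C | intermediate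
17 | iminium trifluoroacetate of 16 with the (2R,5R)-imidazolidinone (not isolated) | CN1C(=O)[C@@H](Cc2ccccc2)[N+](=C/C=C/C(C)(C)CCC/C(C)=C(/Cc2cc(CO[Si](C(C)C)(C(C)C)C(C)C)cc(O[Si](C(C)C)(C(C)C)C(C)C)c2OCc2ccccc2)C(C)=C)[C@H]1C(C)(C)C.[O-]C(=O)C(F)(F)F | intermediate
18 | (4R,4aR,8aS)-1-(Ar-methyl)-2,5,5,8a-tetramethyl-3,4,4a,5,6,7,8,8a-octahydronaphthalene-4-carbaldehyde | CC1=C(Cc2cc(CO[Si](C(C)C)(C(C)C)C(C)C)cc(O[Si](C(C)C)(C(C)C)C(C)C)c2OCc2ccccc2)[C@@]2(C)CCCC(C)(C)[C@H]2[C@H](C=O)C1 | intermediate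
19 | (4aR,8aS)-1-(Ar-methyl)-2,5,5,8a-tetramethyl-3,4,4a,5,6,7,8,8a-octahydronaphthalene | CC1=C(Cc2cc(CO[Si](C(C)C)(C(C)C)C(C)C)cc(O[Si](C(C)C)(C(C)C)C(C)C)c2OCc2ccccc2)[C@@]2(C)CCCC(C)(C)[C@H]2CC1 | intermediate
20 | 2-[(triisopropylsilyl)oxy]-4-{[(triisopropylsilyl)oxy]methyl}-6-{[(4aR,8aS)-2,5,5,8a-tetramethyl-3,4,4a,5,6,7,8,8a-octahydronaphthalen-1-yl]methyl}phenol | CC1=C(Cc2cc(CO[Si](C(C)C)(C(C)C)C(C)C)cc(O[Si](C(C)C)(C(C)C)C(C)C)c2O)[C@@]2(C)CCCC(C)(C)[C@H]2CC1 | intermediate
21 | 2-[(triisopropylsilyl)oxy]-4-{[(triisopropylsilyl)oxy]methyl}-6-{[(4aR,8aS)-2,5,5,8a-tetramethyl-3,4,4a,5,6,7,8,8a-octahydronaphthalen-1-yl]methyl}phenyl hydrogen sulfate | CC1=C(Cc2cc(CO[Si](C(C)C)(C(C)C)C(C)C)cc(O[Si](C(C)C)(C(C)C)C(C)C)c2OS(=O)(=O)O)[C@@]2(C)CCCC(C)(C)[C@H]2CC1 | intermediate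
22 | 2-hydroxy-4-(hydroxymethyl)-6-{[(4aR,8aS)-2,5,5,8a-tetramethyl-3,4,4a,5,6,7,8,8a-octahydronaphthalen-1-yl]methyl}phenyl hydrogen sulfate | CC1=C(Cc2cc(CO)cc(O)c2OS(=O)(=O)O)[C@@]2(C)CCCC(C)(C)[C@H]2CC1 | target

Total step count: 15. Longest linear sequence: 14 steps (steps 1–6 and 8–15; step 7 prepares the tether separately).

**Steps most likely to fail**

Step 11. The cycloaddition may stall because the bond to the fully substituted diene terminus must form at the neopentyl β-carbon of the iminium ion; the acid-sensitive diene may also be protonated and oligomerise first, and facial control may erode if warming is needed. The fallback replaces aminocatalysis by a covalently bound auxiliary and chelating Lewis-acid activation. It sets out from 16: Pinnick oxidation (NaClO2, NaH2PO4, 2-methylbut-2-ene, t-BuOH/H2O) would give (2E,8Z)-9-(Ar-methyl)-4,4,8,10-tetramethylundeca-2,8,10-trienoic acid F1. Acylation of (R)-4-benzyl-1,3-oxazolidin-2-one through the pivaloyl mixed anhydride (t-BuCOCl, Et3N, LiCl, THF) would give the N-trienoyl oxazolidinone F2. Treatment with Me2AlCl in CH2Cl2 at −30 °C would promote the intramolecular Diels–Alder reaction through the chelated s-cis imide, which the (Z)-diene again restricts to the cis-fused, carbonyl-endo mode and the auxiliary benzyl group directs to the same face, giving the cycloadduct imide F3. Reduction with LiBH4 in wet ether would release the auxiliary and give the C6 hydroxymethyl compound F4. Dess–Martin oxidation would return the sequence to 18.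

Step 6. O-Sulfonylation of the stabilised β-diketonate may be incomplete, or the chelate may partly open, which would erode the geometry of the tetrasubstituted alkene. The fallback separates reduction from sulfonylation and changes the leaving group. It sets out from 8: transfer hydrogenation with diethyl 2,6-dimethyl-1,4-dihydropyridine-3,5-dicarboxylate (toluene, 80 °C) would give 3-(Ar-methyl)pentane-2,4-dione F5. Chelation-controlled enol tosylation (TsCl, TMEDA, LiCl, MeCN, 0 °C) would give (2Z)-3-(Ar-methyl)-4-oxopent-2-en-2-yl 4-methylbenzenesulfonate F6. B-alkyl Suzuki–Miyaura coupling of F6 with alkylborane 13 (Pd(OAc)2, SPhos, K3PO4, THF/H2O) would return the sequence to 14.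

Step 9. The basic ylide may deprotonate the hindered enone at its γ-positions instead of adding to the carbonyl, which would scramble the tetrasubstituted alkene geometry and leave ketone unconverted. The fallback is a two-stage Peterson olefination with a non-basic organocerium nucleophile. It sets out from 14: addition of Me3SiCH2Li premixed with CeCl3 (THF, −78 °C) would give the β-hydroxysilane (2E,8Z)-10-hydroxy-9-(Ar-methyl)-N-methoxy-N,4,4,8,10-pentamethyl-11-(trimethylsilyl)undeca-2,8-dienamide F7. Syn-elimination with KH (THF, 0 °C) would return the sequence to 15.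

**Further compounds**

F1 | step 11 | (2E,8Z)-9-(Ar-methyl)-4,4,8,10-tetramethylundeca-2,8,10-trienoic acid | OC(=O)/C=C/C(C)(C)CCC/C(C)=C(/Cc1cc(CO[Si](C(C)C)(C(C)C)C(C)C)cc(O[Si](C(C)C)(C(C)C)C(C)C)c1OCc1ccccc1)C(C)=C
F2 | step 11 | (4R)-4-benzyl-3-[(2E,8Z)-9-(Ar-methyl)-4,4,8,10-tetramethylundeca-2,8,10-trienoyl]-1,3-oxazolidin-2-one | O=C1OC[C@@H](Cc2ccccc2)N1C(=O)/C=C/C(C)(C)CCC/C(C)=C(/Cc1cc(CO[Si](C(C)C)(C(C)C)C(C)C)cc(O[Si](C(C)C)(C(C)C)C(C)C)c1OCc1ccccc1)C(C)=C
F3 | step 11 | (4R)-4-benzyl-3-{[(4R,4aR,8aS)-1-(Ar-methyl)-2,5,5,8a-tetramethyl-3,4,4a,5,6,7,8,8a-octahydronaphthalen-4-yl]carbonyl}-1,3-oxazolidin-2-one | CC1=C(Cc2cc(CO[Si](C(C)C)(C(C)C)C(C)C)cc(O[Si](C(C)C)(C(C)C)C(C)C)c2OCc2ccccc2)[C@@]2(C)CCCC(C)(C)[C@H]2[C@H](C(=O)N2[C@H](Cc3ccccc3)COC2=O)C1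
F4 | step 11 | [(4R,4aR,8aS)-1-(Ar-methyl)-2,5,5,8a-tetramethyl-3,4,4a,5,6,7,8,8a-octahydronaphthalen-4-yl]methanol | CC1=C(Cc2cc(CO[Si](C(C)C)(C(C)C)C(C)C)cc(O[Si](C(C)C)(C(C)C)C(C)C)c2OCc2ccccc2)[C@@]2(C)CCCC(C)(C)[C@H]2[C@H](CO)C1
F5 | step 6 | 3-(Ar-methyl)pentane-2,4-dione | CC(=O)C(Cc1cc(CO[Si](C(C)C)(C(C)C)C(C)C)cc(O[Si](C(C)C)(C(C)C)C(C)C)c1OCc1ccccc1)C(C)=O
F6 | step 6 | (2Z)-3-(Ar-methyl)-4-oxopent-2-en-2-yl 4-methylbenzenesulfonate | CC(=O)/C(Cc1cc(CO[Si](C(C)C)(C(C)C)C(C)C)cc(O[Si](C(C)C)(C(C)C)C(C)C)c1OCc1ccccc1)=C(/C)OS(=O)(=O)c1ccc(C)cc1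
F7 | step 9 | (2E,8Z)-10-hydroxy-9-(Ar-methyl)-N-methoxy-N,4,4,8,10-pentamethyl-11-(trimethylsilyl)undeca-2,8-dienamide | CON(C)C(=O)/C=C/C(C)(C)CCC/C(C)=C(/Cc1cc(CO[Si](C(C)C)(C(C)C)C(C)C)cc(O[Si](C(C)C)(C(C)C)C(C)C)c1OCc1ccccc1)C(C)(O)C[Si](C)(C)C
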